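**Retrosynthetic overview**

- The strategy rests on three of the four catechols. Ring C (the aryl on C2) and rings D and E (the aryls of the two lactates) are 4-alkylbenzene rings whose second OH lies ortho to a phenolic OH, with two equivalent ortho C–H positions. All three are made last, by ortho-hydroxylation of the tris(4-hydroxyphenyl) compound 26; the ring A catechol (C7-OH, C8-OH) is carried from the start.
- 26 comes from its pentabenzyl ether 25, which comes from two Mitsunobu esterifications: C1–CO2H with the S lactate 13 (inversion to R) and C3–CO2H with the R lactate 16 (inversion to S).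
- The cis acid 22 comes from a lactone-enolate Claisen rearrangement of isochromanone 19, which forms C1–C2 and C3=C4 and sets both ring stereocentres. 19 comes from ring A aldehyde 6 and the α-aluminated 4-benzyloxycinnamate made from propiolate 10.
- Ring order: the temporary lactone ring (step 12), then the only new carbocycle C1–C2–C3=C4–C4a–C8a (step 13); no ring forms in the key step.

Key step: step 18

Remark: O-benzyl-L-tyrosine, O-benzyl-D-tyrosine and 4-(benzyloxy)benzaldehyde are taken as commercial starting materials. Compounds 18–22 are racemic and are drawn as the enantiomer that leads to 27; the 1S,2S series is secured in step 14 by separation of diastereomers. Locants: C1 = CH(CO2R), C2 = CH(aryl), C3=C4 = alkene, ring A = C4a–C8a.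

**Ring A aldehyde**

Step 1
Reactants: 1 2,3-dihydroxybenzaldehyde
Product: 2 2,3-bis(benzyloxy)benzaldehyde
Conditions: BnBr, K2CO3, DMF, 60 °C
Reagents that add atoms: benzyl bromide, BrCc1ccccc1
Why: Williamson etherification of both phenols gives benzyl ethers that should survive every later step and leave together in step 17.

Step 2
Reactants: 2 2,3-bis(benzyloxy)benzaldehyde
Product: 3 1-(methylsulfinyl)-1-(methylthio)-2-[2,3-bis(benzyloxy)phenyl]ethene
Conditions: MeS(O)CH2SMe, PhCH2NMe3OH (40% in MeOH), THF, reflux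
Reagents that add atoms: methyl (methylsulfinyl)methyl sulfide, CSCS(C)=O
Why: Knoevenagel-type condensation of the aldehyde with the sulfinyl-stabilised carbanion (first stage of the Ogura–Tsuchihashi arylacetate synthesis) should give the ketene dithioacetal S-oxide, whose alkene geometry and sulfur configuration do not matter.

Step 3
Reactants: 3 1-(methylsulfinyl)-1-(methylthio)-2-[2,3-bis(benzyloxy)phenyl]ethene
Product: 4 ethyl 2-[2,3-bis(benzyloxy)phenyl]acetate
Conditions: HCl, EtOH, rt
Reagents that add atoms: ethanol, CCO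
Why: Acid ethanolysis of the ketene dithioacetal S-oxide (second stage of the Ogura–Tsuchihashi homologation) turns the former aldehyde carbon into the benzylic CH2 of the arylacetate, and aryl benzyl ethers tolerate ethanolic HCl at room temperature.

Step 4
Reactants: 4 ethyl 2-[2,3-bis(benzyloxy)phenyl]acetate
Product: 5 ethyl 2-[2,3-bis(benzyloxy)-6-bromophenyl]acetate
Conditions: NBS, MeCN, 0 °C → rt
Reagents that add atoms: N-bromosuccinimide, O=C1CCC(=O)N1Br
Why: Electrophilic aromatic bromination should go para to the unhindered 3-benzyloxy group (the 2-benzyloxy group is twisted out of conjugation by its two ortho neighbours), which is the position ortho to the acetate chain, as known for 2,3-dialkoxytoluenes and 2,3-dialkoxybenzaldehydes.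

Step 5
Reactants: 5 ethyl 2-[2,3-bis(benzyloxy)-6-bromophenyl]acetate
Product: 6 ethyl 2-[2,3-bis(benzyloxy)-6-formylphenyl]acetate
Conditions: Pd(OAc)2 (cat.), BuPAd2 (cat.), TMEDA, CO/H2 (1:1, 5 bar), PhMe, 100 °C
Reagents that add atoms: carbon monoxide, [C-]#[O+]
Why: Palladium-catalysed reductive carbonylation (formylation) of the aryl bromide by oxidative addition, CO insertion and hydrogenolysis of the acylpalladium should leave the ester and the benzyl ethers alone under the homogeneous catalyst.

**Propiolate**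

Step 6
Reactants: 7 4-(benzyloxy)benzaldehyde
Product: 8 1-(benzyloxy)-4-(2,2-dibromovinyl)benzene
Conditions: CBr4, PPh3, CH2Cl2, 0 °C
Reagents that add atoms: carbon tetrabromide, BrC(Br)(Br)Br
Why: Corey–Fuchs dibromo-olefination, a Wittig-type reaction of Ph3P=CBr2 with the aldehyde.

Step 7
Reactants: 8 1-(benzyloxy)-4-(2,2-dibromovinyl)benzene
Product: 10 allyl 3-[4-(benzyloxy)phenyl]prop-2-ynoate, via lithium acetylide 9 (not isolated)
Conditions: nBuLi (2.1 equiv), THF, −78 → 0 °C; then ClCO2CH2CH=CH2, −78 → 0 °C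
Reagents that add atoms: allyl chloroformate, C=CCOC(=O)Cl
Why: Second stage of the Corey–Fuchs sequence (Br/Li exchange, Fritsch–Buttenberg–Wiechell rearrangement, deprotonation) gives the lithium acetylide, which is C-acylated by the chloroformate.

**Lactates**

Step 8
Reactants: 11 O-benzyl-L-tyrosine
Product: 12 (S)-3-[4-(benzyloxy)phenyl]-2-hydroxypropanoic acid
Conditions: NaNO2, 1 M H2SO4, 1,4-dioxane/H2O, 0 °C → rt
Reagents that add atoms: water, O
Why: Diazotisation of the α-amino acid proceeds with net retention (double inversion through the α-lactone), so the S centre of the amino acid is carried into the lactic acid.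

Step 9
Reactants: 12 (S)-3-[4-(benzyloxy)phenyl]-2-hydroxypropanoic acid
Product: 13 methyl (S)-3-[4-(benzyloxy)phenyl]-2-hydroxypropanoate
Conditions: MeOH, H2SO4 (cat.), reflux
Reagents that add atoms: methanol, CO
Why: Fischer esterification, which does not touch the stereocentre or the benzyl ether.

Step 10
Reactants: 14 O-benzyl-D-tyrosine
Product: 15 (R)-3-[4-(benzyloxy)phenyl]-2-hydroxypropanoic acid
Conditions: NaNO2, 1 M H2SO4, 1,4-dioxane/H2O, 0 °C → rt
Reagents that add atoms: water, O
Why: Diazotisation with net retention through the α-lactone, as in step 8, gives the R hydroxy acid.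

Step 11
Reactants: 15 (R)-3-[4-(benzyloxy)phenyl]-2-hydroxypropanoic acid
Product: 16 methyl (R)-3-[4-(benzyloxy)phenyl]-2-hydroxypropanoate
Conditions: MeOH, H2SO4 (cat.), reflux
Reagents that add atoms: methanol, CO
Why: Fischer esterification without change at the stereocentre.

**Assembly**

Step 12
Reactants: 10 allyl 3-[4-(benzyloxy)phenyl]prop-2-ynoate; 6 ethyl 2-[2,3-bis(benzyloxy)-6-formylphenyl]acetate
Product: 19 rac-5,6-bis(benzyloxy)-1-[(Z)-1-(allyloxycarbonyl)-2-(4-benzyloxyphenyl)vinyl]isochroman-3-one, via vinylalane 17 (not isolated), via hydroxy ester 18 (not isolated)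
Conditions: iBu2AlH, N-methylmorpholine N-oxide, THF, 0 °C; 10, 0 °C; then 6, 0 °C → rt; aq. potassium sodium tartrate; CSA (cat.), CH2Cl2, rt
Reagents that add atoms: none
Why: Syn-hydroalumination of the ynoate (vinylalumination) should give the α-aluminated acrylate with the aryl group cis to the ester, which adds to the aldehyde with retention of alkene geometry, and the δ-hydroxy ester then lactonises to the isochroman-3-one; the new carbinol centre (C4 of the target) forms as a racemate.

Step 13
Reactants: 19 rac-5,6-bis(benzyloxy)-1-[(Z)-1-(allyloxycarbonyl)-2-(4-benzyloxyphenyl)vinyl]isochroman-3-one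
Product: 22 rac-(1S,2S)-3-(allyloxycarbonyl)-7,8-bis(benzyloxy)-2-[4-(benzyloxy)phenyl]-1,2-dihydronaphthalene-1-carboxylic acid, via silyl ketene acetal 20 (not isolated), via trimethylsilyl ester 21 (not isolated)
Conditions: LiN(SiMe3)2, Me3SiCl, Et3N, THF, −78 °C → rt; then PhMe, 80 °C; 1 M HCl work-up
Reagents that add atoms: none
Why: Ireland–Claisen rearrangement of a δ-lactone silyl ketene acetal carrying a 6-alkenyl group (lactone-enolate Claisen): the two-atom aromatic bridge between the termini forces a boat transition state in which the enol ether carbon bonds to the aryl-bearing alkene carbon on the face syn to the departing carboxylate, so the Z alkene (aryl cis to the ester, H turned towards the aromatic bridge) can give only the cis C1/C2 pair together with C3=C4 and the free C1 acid, the S carbinol centre being transferred to 1S,2S; a stepwise enolate SN2′ pathway would give the same product.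

Step 14
Reactants: 22 rac-(1S,2S)-3-(allyloxycarbonyl)-7,8-bis(benzyloxy)-2-[4-(benzyloxy)phenyl]-1,2-dihydronaphthalene-1-carboxylic acid; 13 methyl (S)-3-[4-(benzyloxy)phenyl]-2-hydroxypropanoate
Product: 23 3-allyl 1-[(R)-1-methoxy-1-oxo-3-(4-benzyloxyphenyl)propan-2-yl] (1S,2S)-7,8-bis(benzyloxy)-2-[4-(benzyloxy)phenyl]-1,2-dihydronaphthalene-1,3-dicarboxylate
Conditions: PPh3, DIAD, THF, 0 °C → rt; chromatographic separation from the 1R,2R diastereomer
Reagents that add atoms: none
Why: Mitsunobu esterification, in which the carboxylate of 22 displaces the activated hydroxyl of 13 with inversion (S → R) and, because the acid is never activated, C1–H is not enolised; the enantiopure lactate converts the two enantiomers of 22 into two diastereomeric diesters, so the 1S,2S series is secured here by separation at the cost of at most half the material.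

Step 15
Reactants: 23 the (1S,2S) diester with the (R)-lactate on C1 and the allyl ester on C3
Product: 24 (1S,2S)-7,8-bis(benzyloxy)-2-[4-(benzyloxy)phenyl]-1-{[(R)-1-methoxy-1-oxo-3-(4-benzyloxyphenyl)propan-2-yl]oxycarbonyl}-1,2-dihydronaphthalene-3-carboxylic acid
Conditions: Pd(PPh3)4 (cat.), PhNHMe, THF, rt
Reagents that add atoms: none
Why: Zerovalent palladium ionises the allyl ester and the π-allyl is transferred to N-methylaniline (Tsuji–Trost deallylation), freeing the C3 acid under neutral conditions that should leave C1–H, the benzyl ethers and the lactate untouched.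

Step 16
Reactants: 24 the (1S,2S) C3 acid with the (R)-lactate ester on C1; 16 methyl (R)-3-[4-(benzyloxy)phenyl]-2-hydroxypropanoate
Product: 25 pentabenzyl ether of 26: 1-[(R)-lactate] 3-[(S)-lactate] diester of (1S,2S)-7,8-bis(benzyloxy)-2-[4-(benzyloxy)phenyl]-1,2-dihydronaphthalene-1,3-dicarboxylic acid, both lactates being methyl 3-(4-benzyloxyphenyl)lactates
Conditions: PPh3, DIAD, THF, 0 °C → rt
Reagents that add atoms: none
Why: Second Mitsunobu esterification, with inversion of the R alcohol 16 to the S lactate ester required on the C3 carboxyl, again without acyl activation so that C1 cannot epimerise.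

Step 17
Reactants: 25 pentabenzyl ether of 26
Product: 26 tris(4-hydroxyphenyl) precursor: dimethyl ester with free OH at C7 and C8 of ring A and one OH on each of rings C, D and E
Conditions: BCl3, C6HMe5, CH2Cl2, −78 °C; MeOH quench
Reagents that add atoms: none
Why: Lewis-acid cleavage of the five aryl benzyl ethers with pentamethylbenzene as a non-basic benzyl-cation scavenger should spare the C3=C4 alkene (which hydrogenolysis would reduce), the four esters and the base-labile cis C1 centre.

Step 18
Reactants: 26 tris(4-hydroxyphenyl) precursor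
Product: 27 CNP0237075.1 (target)
Conditions: HpaB oxygenase and HpaC NADH:flavin reductase (4-hydroxyphenylacetate 3-hydroxylase; wild-type panel or engineered HpaB), FAD (cat.), NAD+ (cat.), formate dehydrogenase, HCO2Na, air, sodium L-ascorbate, KH2PO4/K2HPO4 buffer pH 7.0, 10% DMSO, 30 °C; extraction and chromatography under argon
Reagents that add atoms: dioxygen, O=O
Why: Proposed new method: the reductase passes reduced flavin to the oxygenase, where it reacts with O2 to a C4a-hydroperoxyflavin that transfers an electrophilic OH to the carbon ortho to the bound phenolate (electrophilic aromatic substitution, then rearomatisation), and this is repeated on rings C, D and E of 26 until three aryl C–O bonds are made. The closest known reaction type is the ortho-hydroxylation of 4-hydroxyphenylacetate, tyrosol, p-coumarate, tyrosine and stilbene-sized phenols by this enzyme class; a pentaphenolic diester of the size of 26 has not been shown as a substrate, so active-site-enlarged variants may be needed. No ring is closed and no stereocentre is formed, and C1, C2 and both lactate centres are not at risk at pH 7. Regioselectivity needs no control because each 4-alkylphenol ring has two equivalent positions ortho to OH and the mechanism excludes the meta positions. Chemoselectivity rests on the ring A catechol being in place beforehand and on the enzyme having no catechol oxidase activity, so the C3=C4 alkene, the esters and the catechols should persist, with ascorbate and argon work-up guarding the tetracatechol against autoxidation.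

**Compound list**

1 | 2,3-dihydroxybenzaldehyde | O=Cc1cccc(O)c1O | starting material
2 | 2,3-bis(benzyloxy)benzaldehyde | O=Cc1cccc(OCc2ccccc2)c1OCc1ccccc1 | intermediate
3 | 1-(methylsulfinyl)-1-(methylthio)-2-[2,3-bis(benzyloxy)phenyl]ethene (geometry and S configuration immaterial) | CSC(=Cc1cccc(OCc2ccccc2)c1OCc1ccccc1)S(C)=O | intermediate
4 | ethyl 2-[2,3-bis(benzyloxy)phenyl]acetate | CCOC(=O)Cc1cccc(OCc2ccccc2)c1OCc1ccccc1 | intermediate
5 | ethyl 2-[2,3-bis(benzyloxy)-6-bromophenyl]acetate | CCOC(=O)Cc1c(Br)ccc(OCc2ccccc2)c1OCc1ccccc1 | intermediate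
6 | ethyl 2-[2,3-bis(benzyloxy)-6-formylphenyl]acetate | CCOC(=O)Cc1c(C=O)ccc(OCc2ccccc2)c1OCc1ccccc1 | intermediate
7 | 4-(benzyloxy)benzaldehyde | O=Cc1ccc(OCc2ccccc2)cc1 | starting material
8 | 1-(benzyloxy)-4-(2,2-dibromovinyl)benzene | BrC(Br)=Cc1ccc(OCc2ccccc2)cc1 | intermediate
9 | lithium [4-(benzyloxy)phenyl]acetylide (not isolated) | [Li]C#Cc1ccc(OCc2ccccc2)cc1 | intermediate
10 | allyl 3-[4-(benzyloxy)phenyl]prop-2-ynoate | C=CCOC(=O)C#Cc1ccc(OCc2ccccc2)cc1 | intermediate
11 | O-benzyl-L-tyrosine | N[C@@H](Cc1ccc(OCc2ccccc2)cc1)C(=O)O | starting material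
12 | (S)-3-[4-(benzyloxy)phenyl]-2-hydroxypropanoic acid | O[C@@H](Cc1ccc(OCc2ccccc2)cc1)C(=O)O | intermediate
13 | methyl (S)-3-[4-(benzyloxy)phenyl]-2-hydroxypropanoate | COC(=O)[C@@H](O)Cc1ccc(OCc2ccccc2)cc1 | intermediate
14 | O-benzyl-D-tyrosine | N[C@H](Cc1ccc(OCc2ccccc2)cc1)C(=O)O | starting material
15 | (R)-3-[4-(benzyloxy)phenyl]-2-hydroxypropanoic acid | O[C@H](Cc1ccc(OCc2ccccc2)cc1)C(=O)O | intermediate
16 | methyl (R)-3-[4-(benzyloxy)phenyl]-2-hydroxypropanoate | COC(=O)[C@H](O)Cc1ccc(OCc2ccccc2)cc1 | intermediate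
17 | allyl (E)-3-[4-(benzyloxy)phenyl]-2-(diisobutylalumanyl)prop-2-enoate, aryl cis to the ester (not isolated) | C=CCOC(=O)/C(=C\c1ccc(OCc2ccccc2)cc1)[Al](CC(C)C)CC(C)C | intermediate
18 | ethyl 2-{2,3-bis(benzyloxy)-6-[(Z)-2-(allyloxycarbonyl)-3-(4-benzyloxyphenyl)-1-hydroxyprop-2-enyl]phenyl}acetate (racemic, not isolated) | CCOC(=O)Cc1c([C@H](O)/C(C(=O)OCC=C)=C/c2ccc(OCc3ccccc3)cc2)ccc(OCc2ccccc2)c1OCc1ccccc1 | intermediate
19 | 5,6-bis(benzyloxy)-1-[(Z)-1-(allyloxycarbonyl)-2-(4-benzyloxyphenyl)vinyl]isochroman-3-one (racemic; S enantiomer shown) | O=C1Cc2c(OCc3ccccc3)c(OCc3ccccc3)ccc2[C@@H](/C(C(=O)OCC=C)=C/c2ccc(OCc3ccccc3)cc2)O1 | intermediate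
20 | 3-(trimethylsilyloxy)-1H-isochromene from 19 (racemic, not isolated) | C[Si](C)(C)OC1=Cc2c(OCc3ccccc3)c(OCc3ccccc3)ccc2[C@@H](/C(C(=O)OCC=C)=C/c2ccc(OCc3ccccc3)cc2)O1 | intermediate
21 | trimethylsilyl ester of 22 (racemic, not isolated) | C=CCOC(=O)C1=Cc2ccc(OCc3ccccc3)c(OCc3ccccc3)c2[C@@H](C(=O)O[Si](C)(C)C)[C@H]1c1ccc(OCc2ccccc2)cc1 | intermediate
22 | (1S,2S)-3-(allyloxycarbonyl)-7,8-bis(benzyloxy)-2-[4-(benzyloxy)phenyl]-1,2-dihydronaphthalene-1-carboxylic acid (racemic, cis) | C=CCOC(=O)C1=Cc2ccc(OCc3ccccc3)c(OCc3ccccc3)c2[C@@H](C(=O)O)[C@H]1c1ccc(OCc2ccccc2)cc1 | intermediate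
23 | (1S,2S) diester: C1 (R)-lactate, C3 allyl | C=CCOC(=O)C1=Cc2ccc(OCc3ccccc3)c(OCc3ccccc3)c2[C@@H](C(=O)O[C@H](Cc2ccc(OCc3ccccc3)cc2)C(=O)OC)[C@H]1c1ccc(OCc2ccccc2)cc1 | intermediate
24 | (1S,2S) C3 acid with C1 (R)-lactate ester | OC(=O)C1=Cc2ccc(OCc3ccccc3)c(OCc3ccccc3)c2[C@@H](C(=O)O[C@H](Cc2ccc(OCc3ccccc3)cc2)C(=O)OC)[C@H]1c1ccc(OCc2ccccc2)cc1 | intermediate
25 | pentabenzyl ether of 26 | COC(=O)[C@H](Cc1ccc(OCc2ccccc2)cc1)OC(=O)C1=Cc2ccc(OCc3ccccc3)c(OCc3ccccc3)c2[C@@H](C(=O)O[C@H](Cc2ccc(OCc3ccccc3)cc2)C(=O)OC)[C@H]1c1ccc(OCc2ccccc2)cc1 | intermediate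
26 | tris(4-hydroxyphenyl) precursor with ring A catechol | COC(=O)[C@H](Cc1ccc(O)cc1)OC(=O)C1=Cc2ccc(O)c(O)c2[C@@H](C(=O)O[C@H](Cc2ccc(O)cc2)C(=O)OC)[C@H]1c1ccc(O)cc1 | intermediate
27 | CNP0237075.1 | COC(=O)[C@H](Cc1ccc(O)c(O)c1)OC(=O)C1=Cc2ccc(O)c(O)c2[C@@H](C(=O)O[C@H](Cc2ccc(O)c(O)c2)C(=O)OC)[C@H]1c1ccc(O)c(O)c1 | target

**Step count**

Total step count: 18. Longest linear sequence: 12 steps (steps 1–5, then 12–18).

**Steps most likely to fail**

Step 18. The oxygenase may fail to bind the large pentaphenol, may stop at partly hydroxylated stages, may over-hydroxylate ring A, or the catechols may autoxidise during the run. The fallback is a chemical ortho-oxygenation by known reactions and sets out from 26. The ring A catechol is first masked by condensation with phenylboronic acid (PhMe, 4 Å molecular sieves) as the cyclic phenylboronate of 26 F1. IBX in DMF then oxygenates each 4-alkylphenol ring ortho to its OH (phenol to o-quinone by the pentavalent iodine reagent) to the tris(o-quinone) boronate F2. Na2S2O4 in water reduces the three quinones to catechols and the aqueous work-up hydrolyses the boronate, so the sequence comes back to the route at 27.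

Step 13. The silyl ketene acetal may fail to reach the strained boat geometry, and C-silylation, loss of alkene geometry by reversible conjugate addition, or elimination may take over. The fallback builds the ring by a tandem Michael/Horner–Wadsworth–Emmons annulation and sets out from 6. Saponification (LiOH, THF/H2O) gives 2-[2,3-bis(benzyloxy)-6-formylphenyl]acetic acid F3. Carbodiimide esterification (EDC·HCl, DMAP cat.) with 16, with retention, gives the (R)-lactate arylacetate F4. Knoevenagel condensation of 7 with allyl 2-(diethoxyphosphoryl)acetate (TiCl4, N-methylmorpholine) gives allyl 3-[4-(benzyloxy)phenyl]-2-(diethoxyphosphoryl)acrylate F5. With Cs2CO3 in MeCN the arylacetate enolate of F4 adds to F5 to give the phosphonate Michael adduct F6, which closes by intramolecular olefination onto the aldehyde. Under these equilibrating conditions the trans diesters are expected, the (1R,2S) isomer F7 and the (1S,2R) isomer F8, which are separated. Deprotonation of F7 at C1 (LiN(SiMe3)2, THF, −78 °C) and quench with 2,6-di-tert-butylphenol should protonate anti to the C2 aryl group and give the cis ester, which comes back to the route at 23; step 14 is then not needed.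

Step 12. The aluminium allenolate may scramble the alkene geometry before addition, or residual hydride may reduce the aldehyde. The fallback separates C–C bond formation from introduction of the aryl group and sets out from 6. MgI2-promoted coupling of 6 with allyl propiolate (CH2Cl2, 0 °C) gives the (Z)-β-iodo hydroxy ester F9, with iodine cis to the ester. Lactonisation (CSA cat.) gives the iodovinyl isochromanone F10. Suzuki–Miyaura coupling with 4-(benzyloxy)phenylboronic acid (Pd(OAc)2, SPhos, K3PO4, THF/H2O, rt), with retention of alkene geometry, comes back to the route at 19.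

**Further compounds**

F1 | step 18 | cyclic phenylboronate of 26 at the ring A catechol | COC(=O)[C@H](Cc1ccc(O)cc1)OC(=O)C1=Cc2ccc3OB(c4ccccc4)Oc3c2[C@@H](C(=O)O[C@H](Cc2ccc(O)cc2)C(=O)OC)[C@H]1c1ccc(O)cc1
F2 | step 18 | tris(o-quinone) boronate | COC(=O)[C@H](CC1=CC(=O)C(=O)C=C1)OC(=O)C1=Cc2ccc3OB(c4ccccc4)Oc3c2[C@@H](C(=O)O[C@H](CC2=CC(=O)C(=O)C=C2)C(=O)OC)[C@H]1C1=CC(=O)C(=O)C=C1
F3 | step 13 | 2-[2,3-bis(benzyloxy)-6-formylphenyl]acetic acid | OC(=O)Cc1c(C=O)ccc(OCc2ccccc2)c1OCc1ccccc1
F4 | step 13 | methyl (R)-2-{2-[2,3-bis(benzyloxy)-6-formylphenyl]acetoxy}-3-[4-(benzyloxy)phenyl]propanoate | COC(=O)[C@@H](Cc1ccc(OCc2ccccc2)cc1)OC(=O)Cc1c(C=O)ccc(OCc2ccccc2)c1OCc1ccccc1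
F5 | step 13 | allyl 3-[4-(benzyloxy)phenyl]-2-(diethoxyphosphoryl)acrylate | C=CCOC(=O)C(=Cc1ccc(OCc2ccccc2)cc1)P(=O)(OCC)OCC
F6 | step 13 | phosphonate Michael adduct of F4 and F5 (diastereomer mixture, not isolated) | COC(=O)[C@@H](Cc1ccc(OCc2ccccc2)cc1)OC(=O)C(c1c(C=O)ccc(OCc2ccccc2)c1OCc1ccccc1)C(c1ccc(OCc2ccccc2)cc1)C(C(=O)OCC=C)P(=O)(OCC)OCC
F7 | step 13 | (1R,2S) trans isomer of 23 | C=CCOC(=O)C1=Cc2ccc(OCc3ccccc3)c(OCc3ccccc3)c2[C@H](C(=O)O[C@H](Cc2ccc(OCc3ccccc3)cc2)C(=O)OC)[C@H]1c1ccc(OCc2ccccc2)cc1
F8 | step 13 | (1S,2R) trans isomer of 23 | C=CCOC(=O)C1=Cc2ccc(OCc3ccccc3)c(OCc3ccccc3)c2[C@@H](C(=O)O[C@H](Cc2ccc(OCc3ccccc3)cc2)C(=O)OC)[C@@H]1c1ccc(OCc2ccccc2)cc1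
F9 | step 12 | ethyl 2-{2,3-bis(benzyloxy)-6-[(Z)-2-(allyloxycarbonyl)-1-hydroxy-3-iodoprop-2-enyl]phenyl}acetate (racemic) | CCOC(=O)Cc1c(C(O)/C(C(=O)OCC=C)=C/I)ccc(OCc2ccccc2)c1OCc1ccccc1
F10 | step 12 | 5,6-bis(benzyloxy)-1-[(Z)-1-(allyloxycarbonyl)-2-iodovinyl]isochroman-3-one (racemic) | O=C1Cc2c(OCc3ccccc3)c(OCc3ccccc3)ccc2C(/C(C(=O)OCC=C)=C/I)O1
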